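Ring C (the pyranone) is disconnected across C2–C3 and C4–C4a, so that ring A with its O1–CH2 arm acts as a cationic 2-oxadiene (C2 electrophile, C4a nucleophile) and the C3–C4 unit with the chromene ring B arrives as a siloxy alkyne, a ketene equivalent. The key step is a formal [4+2] annulation: an aryloxymethyl oxocarbenium ion alkylates the alkyne at C3 and the silyl ketenium ion so formed acylates C4a of the symmetric, phloroglucinol-type ring A. It delivers the C4 silyl enol ether, whose C3 is then set by catalytic enantioselective protonation before global debenzylation.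

Key step: step 6

Remark on the chemistry: the target center is (3S). The sense of induction of the chiral acid in step 7 cannot be fixed on paper; the catalyst is used as the enantiomer that leads to the (3S)-ketone in a test run. Compounds 1, 2 and 9 and all reagents are taken as commercial.

Step 1
Reactants: 1 4-(benzyloxy)-2-hydroxybenzaldehyde; 2 3-chloro-3-methylbut-1-yne
Product: 3 4-(benzyloxy)-2-[(2-methylbut-3-yn-2-yl)oxy]benzaldehyde
Conditions: DBU, CuCl2·2H2O (cat.), MeCN, 0 °C → rt
Reagents that add atoms: none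
Why: Copper-catalysed propargylic etherification of the phenol with the tertiary propargylic chloride should alkylate the only free hydroxyl, although it is hydrogen-bonded to the aldehyde; no stereocenter is formed.

Step 2
Reactants: 3 4-(benzyloxy)-2-[(2-methylbut-3-yn-2-yl)oxy]benzaldehyde
Product: 4 5-(benzyloxy)-2,2-dimethyl-2H-chromene-8-carbaldehyde
Conditions: o-dichlorobenzene, 180 °C
Reagents that add atoms: none
Why: Aromatic propargyl Claisen rearrangement to the only free ortho carbon, then enolisation, 1,5-hydrogen shift and oxa-6π electrocyclisation, should give the 2,2-dimethyl-2H-chromene with its ring oxygen ortho to the aldehyde, as ring B requires.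

Step 3
Reactants: 4 5-(benzyloxy)-2,2-dimethyl-2H-chromene-8-carbaldehyde
Product: 5 5-(benzyloxy)-8-ethynyl-2,2-dimethyl-2H-chromene
Conditions: dimethyl (1-diazo-2-oxopropyl)phosphonate, K2CO3, MeOH, rt
Reagents that add atoms: dimethyl (1-diazo-2-oxopropyl)phosphonate, COP(=O)(OC)C(=[N+]=[N-])C(C)=O
Why: Seyferth–Gilbert homologation with the Ohira–Bestmann reagent should turn the aryl aldehyde into the terminal alkyne under conditions that leave the benzyl ether and the chromene untouched.

Step 4
Reactants: 5 5-(benzyloxy)-8-ethynyl-2,2-dimethyl-2H-chromene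
Product: 8 ({[5-(benzyloxy)-2,2-dimethyl-2H-chromen-8-yl]ethynyl}oxy)tri(propan-2-yl)silane, via lithium acetylide 6 (not isolated), via lithium ynolate 7 (not isolated)
Conditions: n-BuLi, THF, −78 °C; LiOOt-Bu (from t-BuOOH and LiN(SiMe3)2), −78 → 0 °C; i-Pr3SiOTf, −78 → 0 °C
Reagents that add atoms: tert-butyl hydroperoxide, CC(C)(C)OO; triisopropylsilyl trifluoromethanesulfonate, CC(C)[Si](OS(=O)(=O)C(F)(F)F)(C(C)C)C(C)C
Why: Oxidation of the lithium acetylide by lithium tert-butyl peroxide to the lithium ynolate, then O-silylation (the ynolate route to siloxy alkynes), should give the stable silyl ynol ether, because the bulky silyl triflate reacts at oxygen and not at carbon.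

Step 5
Reactants: 9 3,5-bis(benzyloxy)phenol
Product: 11 [3,5-bis(benzyloxy)phenoxy]methyl 2,2-dimethylpropanoate, via sodium phenoxide 10 (not isolated)
Conditions: NaH, DMF, 0 °C; chloromethyl pivalate, NaI (cat.), 0 °C → rt
Reagents that add atoms: chloromethyl pivalate, CC(C)(C)C(=O)OCCl
Why: Williamson O-alkylation of the sodium phenoxide with the chloromethyl ester should give the aryloxymethyl pivalate, the hindered pivaloyl group suppressing acyl transfer to the phenoxide.

Step 6
Reactants: 11 [3,5-bis(benzyloxy)phenoxy]methyl 2,2-dimethylpropanoate; 8 ({[5-(benzyloxy)-2,2-dimethyl-2H-chromen-8-yl]ethynyl}oxy)tri(propan-2-yl)silane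
Product: 14 5,7-bis(benzyloxy)-3-[5-(benzyloxy)-2,2-dimethyl-2H-chromen-8-yl]-4-[(triisopropylsilyl)oxy]-2H-chromene, via aryloxymethyl oxocarbenium triflate 12 (not isolated), via silyl ketenium triflate 13 (not isolated)
Conditions: 8 (1.3 equiv), 2,6-di-tert-butyl-4-methylpyridine (1.5 equiv), TMSOTf (1.2 equiv, slow addition), CH2Cl2, −78 → −20 °C; Et3N quench
Reagents that add atoms: none
Why: Proposed new method: TMSOTf ionises the pivalate of 11 to the aryloxymethyl oxocarbenium ion 12, the nucleophilic aryl-bearing carbon of siloxy alkyne 8 attacks it (C2–C3) to give the silyl ketenium ion 13, and 13 acylates the ortho carbon of ring A (C4–C4a) before the hindered pyridine removes the arenium proton. The closest known reaction types are the oxa-Povarov annulation of aryl oxocarbenium ions with alkenes and the acid-triggered arene cyclisation of siloxy alkynes through silyl ketenium ions, merged here with a carbon electrophile in place of the proton. The pyranone ring closes as a six-membered ring by attack of the arene on the sp carbon of the ketenium ion, exo-dig with respect to the C=O+ bond that is consumed. No stereocenter is formed, because C3 is stored as the trigonal carbon of a triisopropylsilyl enol ether for step 7. The step needs capture of 12 by the alkyne and not by a second ring A, which the far higher π-nucleophilicity of the siloxy alkyne, its excess and the slow addition of TMSOTf at −78 °C should secure, and addition at the aryl-bearing alkyne carbon, which the oxygen donor dictates. The two ortho positions of ring A are equivalent by symmetry and each is activated by three oxygen substituents, so one regioisomer should result.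

Step 7
Reactants: 14 5,7-bis(benzyloxy)-3-[5-(benzyloxy)-2,2-dimethyl-2H-chromen-8-yl]-4-[(triisopropylsilyl)oxy]-2H-chromene
Product: 15 (3S)-5,7-bis(benzyloxy)-3-[5-(benzyloxy)-2,2-dimethyl-2H-chromen-8-yl]-2,3-dihydro-4H-chromen-4-one
Conditions: 3,3'-bis(2,4,6-triisopropylphenyl)-1,1'-binaphthyl-2,2'-diyl N-triflyl thiophosphoramide (5 mol %, the enantiomer that gives the (3S)-ketone), PhOH (1.2 equiv), toluene, 0 °C → rt
Reagents that add atoms: none
Why: Catalytic enantioselective protonation of a silyl enol ether of an α-aryl cyclic ketone by a chiral Brønsted acid, with phenol as stoichiometric proton source and silyl acceptor, should deliver the proton to one face of C3 within the chiral ion pair, so the catalyst sets the (3S) center.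

Step 8
Reactants: 15 (3S)-5,7-bis(benzyloxy)-3-[5-(benzyloxy)-2,2-dimethyl-2H-chromen-8-yl]-2,3-dihydro-4H-chromen-4-one
Product: 16 (3S)-5,7-dihydroxy-3-(5-hydroxy-2,2-dimethyl-2H-chromen-8-yl)-2,3-dihydro-4H-chromen-4-one
Conditions: BCl3 (1 M in CH2Cl2), pentamethylbenzene, CH2Cl2, −78 °C; MeOH/CHCl3 quench at −78 °C
Reagents that add atoms: none
Why: Lewis acid debenzylation of the three aryl benzyl ethers with BCl3 and pentamethylbenzene as a non-basic benzyl cation scavenger should free the phenols at −78 °C without base, so the enolisable C3 center and the chromene should survive.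

Compound list
1 | 4-(benzyloxy)-2-hydroxybenzaldehyde | O=Cc1ccc(OCc2ccccc2)cc1O | starting material
2 | 3-chloro-3-methylbut-1-yne | CC(C)(Cl)C#C | starting material
3 | 4-(benzyloxy)-2-[(2-methylbut-3-yn-2-yl)oxy]benzaldehyde | O=Cc1ccc(OCc2ccccc2)cc1OC(C)(C)C#C | intermediate
4 | 5-(benzyloxy)-2,2-dimethyl-2H-chromene-8-carbaldehyde | CC1(C)C=Cc2c(OCc3ccccc3)ccc(C=O)c2O1 | intermediate
5 | 5-(benzyloxy)-8-ethynyl-2,2-dimethyl-2H-chromene | CC1(C)C=Cc2c(OCc3ccccc3)ccc(C#C)c2O1 | intermediate
6 | lithium acetylide of 5 (not isolated) | CC1(C)C=Cc2c(OCc3ccccc3)ccc(C#C[Li])c2O1 | intermediate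
7 | lithium 2-[5-(benzyloxy)-2,2-dimethyl-2H-chromen-8-yl]ethyn-1-olate, the lithium ynolate (not isolated) | CC1(C)C=Cc2c(OCc3ccccc3)ccc(C#CO[Li])c2O1 | intermediate
8 | ({[5-(benzyloxy)-2,2-dimethyl-2H-chromen-8-yl]ethynyl}oxy)tri(propan-2-yl)silane | CC1(C)C=Cc2c(OCc3ccccc3)ccc(C#CO[Si](C(C)C)(C(C)C)C(C)C)c2O1 | intermediate
9 | 3,5-bis(benzyloxy)phenol | Oc1cc(OCc2ccccc2)cc(OCc2ccccc2)c1 | starting material
10 | sodium 3,5-bis(benzyloxy)phenoxide (not isolated) | [Na+].[O-]c1cc(OCc2ccccc2)cc(OCc2ccccc2)c1 | intermediate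
11 | [3,5-bis(benzyloxy)phenoxy]methyl 2,2-dimethylpropanoate | CC(C)(C)C(=O)OCOc1cc(OCc2ccccc2)cc(OCc2ccccc2)c1 | intermediate
12 | [3,5-bis(benzyloxy)phenyl](methylidene)oxonium trifluoromethanesulfonate, the aryloxymethyl oxocarbenium ion (not isolated) | C=[O+]c1cc(OCc2ccccc2)cc(OCc2ccccc2)c1.[O-]S(=O)(=O)C(F)(F)F | intermediate
13 | O-triisopropylsilyl ketenium trifluoromethanesulfonate carrying the ring B aryl group and the aryloxymethyl group on C3 (not isolated) | CC(C)[Si](C(C)C)(C(C)C)[O+]=C=C(COc1cc(OCc2ccccc2)cc(OCc2ccccc2)c1)c1ccc(OCc2ccccc2)c2C=CC(C)(C)Oc12.[O-]S(=O)(=O)C(F)(F)F | intermediate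
14 | 5,7-bis(benzyloxy)-3-[5-(benzyloxy)-2,2-dimethyl-2H-chromen-8-yl]-4-[(triisopropylsilyl)oxy]-2H-chromene | CC1(C)C=Cc2c(OCc3ccccc3)ccc(C3=C(O[Si](C(C)C)(C(C)C)C(C)C)c4c(OCc5ccccc5)cc(OCc5ccccc5)cc4OC3)c2O1 | intermediate
15 | (3S)-5,7-bis(benzyloxy)-3-[5-(benzyloxy)-2,2-dimethyl-2H-chromen-8-yl]-2,3-dihydro-4H-chromen-4-one | CC1(C)C=Cc2c(OCc3ccccc3)ccc([C@H]3COc4cc(OCc5ccccc5)cc(OCc5ccccc5)c4C3=O)c2O1 | intermediate
16 | (3S)-5,7-dihydroxy-3-(5-hydroxy-2,2-dimethyl-2H-chromen-8-yl)-2,3-dihydro-4H-chromen-4-one | CC1(C)C=Cc2c(O)ccc([C@H]3COc4cc(O)cc(O)c4C3=O)c2O1 | target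

Total step count: 8
Longest linear sequence: 7 steps (steps 1, 2, 3, 4, 6, 7, 8)

Steps most likely to fail

Step 6 (key step, proposed new method). The oxocarbenium ion may be consumed by Friedel–Crafts alkylation of a second ring A (oligomerisation). The ketenium ion may also be intercepted by the chromene oxygen of ring B before ring A closes, or the siloxy alkyne may be lost by protonolysis. The fallback uses known chemistry and makes the same two bonds one after the other; it sets out from 8 and 11 and comes back to the route at 14. Siloxy alkyne 8 is hydrolysed (Bu4NF, wet THF, 0 °C) to [5-(benzyloxy)-2,2-dimethyl-2H-chromen-8-yl]acetic acid F1. Double silylation (LiN(SiMe3)2, Me3SiCl, THF, −78 °C) gives 5-(benzyloxy)-8-[2,2-bis(trimethylsilyloxy)ethenyl]-2,2-dimethyl-2H-chromene F2. F2 is alkylated by pivalate 11 under TMSOTf catalysis (Mukaiyama-type alkylation with an α-acyloxy ether, CH2Cl2, −78 °C) and gives, after aqueous work-up, racemic 3-[3,5-bis(benzyloxy)phenoxy]-2-[5-(benzyloxy)-2,2-dimethyl-2H-chromen-8-yl]propanoic acid F3. Trifluoroacetic anhydride (CH2Cl2, 0 °C) closes ring C by intramolecular Friedel–Crafts acylation to racemic 5,7-bis(benzyloxy)-3-[5-(benzyloxy)-2,2-dimethyl-2H-chromen-8-yl]chroman-4-one F4. KN(SiMe3)2 and i-Pr3SiOTf (THF, −78 °C) then convert F4 into enol ether 14.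

Step 7. Facial discrimination in the proton transfer to the crowded, tetrasubstituted triisopropylsilyl enol ether may be insufficient, or the silyl transfer to phenol may be too slow for turnover. The fallback is a palladium-catalysed decarboxylative asymmetric protonation, a reaction type established for α-aryl cyclic ketones, isoflavanones included. It sets out from 14 and comes back at 15. Fluoride-triggered O-acylation of 14 with allyl chloroformate (Bu4N[Ph3SiF2], THF, −78 °C) gives allyl 5,7-bis(benzyloxy)-3-[5-(benzyloxy)-2,2-dimethyl-2H-chromen-8-yl]-2H-chromen-4-yl carbonate F5. Pd2(dba)3, a tert-butyl phosphinooxazoline ligand and Meldrum's acid as proton source (1,4-dioxane, rt) then release CO2 and protonate the chiral palladium enolate to 15.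

Step 8. BCl3 may promote enolisation of C3 and erode the enantiomeric purity, or may hydrochlorinate or open the chromene of ring B during debenzylation. The fallback removes the benzyl groups before the stereocenter exists and carries silyl ethers through the protonation. It sets out from 14 and comes back at 16. BCl3 and pentamethylbenzene (CH2Cl2, −78 °C, MeOH quench) convert 14 into racemic 5,7-dihydroxy-3-(5-hydroxy-2,2-dimethyl-2H-chromen-8-yl)chroman-4-one F6. t-BuMe2SiOTf and Et3N (CH2Cl2, 0 °C) give 5,7-bis(tert-butyldimethylsilyloxy)-3-[5-(tert-butyldimethylsilyloxy)-2,2-dimethyl-2H-chromen-8-yl]-4-(tert-butyldimethylsilyloxy)-2H-chromene F7. Enantioselective protonation as in step 7 gives (3S)-5,7-bis(tert-butyldimethylsilyloxy)-3-[5-(tert-butyldimethylsilyloxy)-2,2-dimethyl-2H-chromen-8-yl]chroman-4-one F8. HF·pyridine (THF, 0 °C) then frees the three phenols under non-basic conditions to give 16.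

Further compounds
F1 | step 6 | [5-(benzyloxy)-2,2-dimethyl-2H-chromen-8-yl]acetic acid | CC1(C)C=Cc2c(OCc3ccccc3)ccc(CC(=O)O)c2O1
F2 | step 6 | 5-(benzyloxy)-8-[2,2-bis(trimethylsilyloxy)ethenyl]-2,2-dimethyl-2H-chromene | C[Si](C)(C)OC(O[Si](C)(C)C)=Cc1ccc(OCc2ccccc2)c2C=CC(C)(C)Oc12
F3 | step 6 | racemic 3-[3,5-bis(benzyloxy)phenoxy]-2-[5-(benzyloxy)-2,2-dimethyl-2H-chromen-8-yl]propanoic acid | OC(=O)C(COc1cc(OCc2ccccc2)cc(OCc2ccccc2)c1)c1ccc(OCc2ccccc2)c2C=CC(C)(C)Oc12
F4 | step 6 | racemic 5,7-bis(benzyloxy)-3-[5-(benzyloxy)-2,2-dimethyl-2H-chromen-8-yl]chroman-4-one | CC1(C)C=Cc2c(OCc3ccccc3)ccc(C3COc4cc(OCc5ccccc5)cc(OCc5ccccc5)c4C3=O)c2O1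
F5 | step 7 | allyl 5,7-bis(benzyloxy)-3-[5-(benzyloxy)-2,2-dimethyl-2H-chromen-8-yl]-2H-chromen-4-yl carbonate | C=CCOC(=O)OC1=C(c2ccc(OCc3ccccc3)c3C=CC(C)(C)Oc23)COc2cc(OCc3ccccc3)cc(OCc3ccccc3)c12
F6 | step 8 | racemic 5,7-dihydroxy-3-(5-hydroxy-2,2-dimethyl-2H-chromen-8-yl)chroman-4-one | CC1(C)C=Cc2c(O)ccc(C3COc4cc(O)cc(O)c4C3=O)c2O1
F7 | step 8 | 5,7-bis(tert-butyldimethylsilyloxy)-3-[5-(tert-butyldimethylsilyloxy)-2,2-dimethyl-2H-chromen-8-yl]-4-(tert-butyldimethylsilyloxy)-2H-chromene | CC1(C)C=Cc2c(O[Si](C)(C)C(C)(C)C)ccc(C3=C(O[Si](C)(C)C(C)(C)C)c4c(O[Si](C)(C)C(C)(C)C)cc(O[Si](C)(C)C(C)(C)C)cc4OC3)c2O1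
F8 | step 8 | (3S)-5,7-bis(tert-butyldimethylsilyloxy)-3-[5-(tert-butyldimethylsilyloxy)-2,2-dimethyl-2H-chromen-8-yl]chroman-4-one | CC1(C)C=Cc2c(O[Si](C)(C)C(C)(C)C)ccc([C@H]3COc4cc(O[Si](C)(C)C(C)(C)C)cc(O[Si](C)(C)C(C)(C)C)c4C3=O)c2O1
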